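## Structural features

Gancaonin G is an isoflavone in which benzene ring A is fused through C4a–C8a to the 4-pyranone ring C, and the 4-hydroxyphenyl ring B sits on C3. The molecule has no stereocentre, so no configuration has to be set and none stand next to each other. Ring A is a fully differentiated phloroglucinol: the ring oxygen O1 on C8a, a free hydroxyl on C5 (hydrogen-bonded to the C4 carbonyl), a prenyl group on C6, a methoxyl on C7 and hydrogen only on C8. The fragile parts are the trisubstituted prenyl alkene, which is sensitive to electrophiles, to hydrogenation and above all to acid (acid closes a dimethylchroman ring onto a free neighbouring phenol), the C2 position of the pyranone, which hydroxide and other hard nucleophiles open, and the electron-rich ring A. The real difficulty is regiochemical: the acyl carbon C4 must go onto C4a between two oxygens, the prenyl group onto C6 and not C8, and exactly one ring-A oxygen must carry methyl, whereas classical acid-mediated acylation and prenylation of phloroglucinols give mixtures and endanger the alkene. The key step exploits the fact that O1–C8a and C4–C4a lie on neighbouring carbons with the C5 oxygen directly beside C4a, which is the oxygen/acyl pattern left behind when a carboxylate adds to an aryne flanked by one alkoxy group and the acyl group then shifts to the carbanion. With both ring-A ethers carried as methyl ethers, the ring-A phenol has a mirror plane, its two ortho positions are equivalent, and only one aryne can arise. The price is that the peri 5-O-methyl group must be told apart from the 7-O-methyl group at the end, which the chelating C4 carbonyl allows.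

## Logic of the disconnections

23 back to 22: the last forward operation cleaves the methyl–O5 bond, so in the backward sense a methyl group is placed on O5. Carrying O5 as a methyl ether keeps ring A symmetric through the whole route and removes any need to differentiate the two oxygens that flank the prenyl group. The forward step must cleave only the peri ether and must not let the new hydroxyl add to the alkene, so a chelation-controlled, non-protic reagent is required.

22 back to 21: the O4'–CH2 bond of a methoxymethyl acetal is restored. The ring-B phenol must be covered because a free phenol would add to the aryne, and the acetal is introduced on the side branch at no cost to the main line. In the forward direction it is removed with acid while O5 is still methylated, so that no free phenol neighbours the prenyl alkene when acid is present; the demand is an acid mild enough to leave the alkene untouched.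

21 back to 19: the O1–C2 and C2–C3 bonds are cut, and C2 becomes a one-carbon electrophile at the formate oxidation level. Ring C disappears and an open-chain ortho-hydroxyaryl benzyl ketone remains. The forward step needs a free phenol ortho to the ketone, an activated methylene and a non-acidic reagent.

19 back to 13 and 16 (key disconnection): the C4–C4a and O1–C8a bonds are cut. Both partners become simple: an arylacetic acid that brings C4, C3, ring B and the oxygen that becomes O1, and a silyl triflate that brings ring A as an aryne. The forward step must add the carboxylate oxygen to the aryne carbon remote from the flanking methoxyl, and the acyl shift must outrun protonation of the aryl anion.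

16 back to 14: the phenol O–CH2 bond of the acetal is cut. Double alkylation followed by saponification of the labile ester in the same flask keeps this to one step. The forward step must leave the aryl acetal intact while the ester is hydrolysed and the acid is set free.

13 back to 11, 7 and 6: the O–S bond of the triflate, the ring C–Si bond and the carbamate O–C bond are cut. The carbamate on the phenol oxygen directs lithiation to the position between itself and a methoxyl; by symmetry there is only one such position. The lithiation must be faster than removal of the benzylic–allylic protons of the prenyl group. Carbamate cleavage and triflation share one flask, so 13 is reached from 6 in three steps.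

6 back to 5, 2, 3 and 1: the ring–CH2 bond of the prenyl group and the O–Si bond of a temporary silyl ether are cut. With the phenol oxygen under a bulky, non-directing silyl group, the carbon between the two methoxyls is the preferred site of lithiation, so 1 and 3 suffice. The forward step needs that regiochemistry and a direct (not allylically transposed) alkylation. Three steps lead to 6.

## Other disconnections considered

Alternative 1: The cut is the C2=C3 double bond of ring C. The forward key step would be ring-closing metathesis of the diene 2-[4-(benzyloxy)phenyl]-1-[2-(ethenyloxy)-4,6-dimethoxyphenyl]prop-2-en-1-one A1. The aryl vinyl ether and the 1,1-disubstituted enone alkene of A1 would be joined by the molybdenum imido alkylidene Mo(N-2,6-iPr2C6H3)(CHCMe2Ph)[OCMe(CF3)2]2 A2, with loss of the two terminal methylene groups, to give 4'-benzyloxy-5,7-dimethoxyisoflavone A3.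
- In its favour: the closure of A1 to A3 is neutral, catalytic and free of regiochemical ambiguity, and a molybdenum alkylidene such as A2 accepts enol ethers.
- Against it here: A1 must itself come from an ortho-hydroxy deoxybenzoin of the same type as 19, so the cut does not address the placement of the acyl carbon on ring A. It then needs α-methylenation and O-vinylation before the metathesis, three operations for what one amide acetal condensation does in the chosen plan.
- A3 carries no prenyl group. C6 would have to be prenylated afterwards, where C6 and C8 compete, and the benzyl ether of A3 could then not be removed by hydrogenolysis without saturating the alkene. The electron-poor, 1,1-disubstituted enone alkene of A1 is also a slow metathesis partner, and A2 is air-sensitive and tolerates no free phenol.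
- Comparison: on structure the chosen plan fixes every ring-A substituent before ring C is made, while the route through A1 and A3 postpones the hardest one. On mechanism the two ring closures are equal in regiochemical certainty, and the metathesis with A2 is the equal or the better in mildness. On step economy it is worse by at least two steps plus the late prenylation. The peri ether cleavage is needed in both.

Alternative 2: The cut removes four bonds of ring A (C8–C8a, C7–C8, C5–C6, C4a–C5), so ring A is built onto a preformed aryl pyranone. The forward key step would irradiate 2-(2-diazoacetyl)-5-[4-(tert-butyldimethylsilyloxy)phenyl]-4H-pyran-4-one A4 with 1-methoxy-5-methylhex-4-en-1-yne A5. Wolff rearrangement of A4 gives a pyranonyl ketene, [2+2] addition to A5 gives a cyclobutenone, four-electron ring opening gives a dienyl ketene, and six-electron electrocyclisation with tautomerisation gives 4'-O-tert-butyldimethylsilyl gancaonin G A6. Removal of the silyl group of A6 with fluoride would then complete the synthesis.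
- In its favour: it is the most convergent plan, and the polarity of the ketene from A4 and of the ynol ether A5 places the prenyl group between the new hydroxyl and the methoxyl with certainty. On regiocontrol it is the equal of the chosen plan.
- The 5-hydroxyl of A6 arrives free, so no ether has to be cleaved next to the prenyl group and the last step from A6 to 23 is a desilylation. On the end game it is better than the chosen plan.
- Against it here: neither A4 nor A5 is a catalogue compound. A4 needs an aryl-substituted pyranone carboxylic acid and a diazo ketone synthesis, and A5 is a volatile, acid-sensitive ynol ether.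
- The pyranone chromophore of A4 and the isoflavone A6 absorb where the diazo ketone does, so competing pyranone photochemistry and light filtering by A6 are to be expected. The phenol of A6 can also be acylated by ketene not yet consumed.
- Comparison: the key step from A4 and A5 to A6 would form four bonds and a ring against two bonds in the chosen plan. The overall count is not expected to be lower, because A4 and A5 each need several steps, whereas the chosen plan draws on a symmetric phenol and a commercial acid.

Alternative 3: The cut removes C4a–C4 and C3–C4, and C4 comes from carbon monoxide A8. The forward key step would treat 1-iodo-2,4-dimethoxy-3-(3-methylbut-2-enyl)-6-{(E)-2-[4-(methoxymethoxy)phenyl]ethenoxy}benzene A7 under A8 with Pd(OAc)2 A9, PCy3 A10 and CsOPiv A11. Zerovalent palladium, formed from A9 and A10, inserts into the C4a–iodine bond of A7, A8 inserts to give an acylpalladium species, pivalate from A11 assists metalation of the enol ether C3–H, and reductive elimination closes ring C. The product is 5,7-dimethoxy-4'-(methoxymethoxy)-6-(3-methylbut-2-enyl)isoflavone A12, and A12 is the same compound as 21.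
- In its favour: because A12 is identical with 21, the end game is the same and therefore equal. From 6 only iodination, O-alkenylation to A7 and the carbonylation under A8 would be needed, against five steps (4, 5, 6, 8, 9) in the chosen plan, so on step count it is the better by about two steps. It also avoids an organolithium step on a prenylated arene, and A9, A10 and A11 are ordinary catalogue reagents.
- Against it here: the E enol ether of A7 has to be made stereodefined on an ortho-iodophenol without touching the C–I bond. Oxidative addition of the zerovalent palladium from A9 and A10 at a C–I bond flanked by two oxygen substituents is slow, and direct arylation without insertion of A8 would give a 3-arylbenzofuran.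
- Carbonylative acylation of an enol ether C–H bond with the help of pivalate from A11, leading to a 3-arylchromone such as A12, is far less established than carbonylative routes to 2-substituted chromones, and A8 is a toxic gas that has to be handled under pressure.
- Comparison: on structure both plans use 6 and its symmetry. On mechanism regiocontrol is equal in principle (position of iodine in A7 versus polarisation of the aryne). The way through A7 to A12 is shorter on paper but rests on a less secure key step.

Key step: step 8

Remark: enaminone 20 is written as its E isomer; this is an assumption without consequence, because the geometry is lost on ring closure. The insertion product 19 is named with lowest locants (6-hydroxy-2,4-dimethoxy-3-prenylphenyl).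

## Route

Step 1
Reactants: 1 3,5-dimethoxyphenol
Product: 2 (3,5-dimethoxyphenoxy)tri(propan-2-yl)silane
Conditions: TIPSCl, imidazole, DMF, rt
Reagents that add atoms: chlorotri(propan-2-yl)silane (TIPSCl), CC(C)[Si](Cl)(C(C)C)C(C)C
Why: Standard silyl ether formation on a phenol; the bulky silyl group removes the acidic proton, is a poor director of lithiation and shields both of its ortho positions, which prepares the regiochemistry of step 2.

Step 2
Reactants: 2 (3,5-dimethoxyphenoxy)tri(propan-2-yl)silane; 3 1-bromo-3-methylbut-2-ene (prenyl bromide)
Product: 5 [3,5-dimethoxy-4-(3-methylbut-2-enyl)phenoxy]tri(propan-2-yl)silane, via [2,6-dimethoxy-4-(triisopropylsilyloxy)phenyl]lithium 4 (not isolated)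
Conditions: n-BuLi, THF, 0 °C → rt; CuBr·SMe2 (10 mol%), then 3, −78 °C → rt
Reagents that add atoms: none
Why: Directed ortho-metalation at the carbon between the two methoxyl groups (cooperative direction, silyloxy group non-directing), then copper-assisted SN2 allylation of the aryl anion at the unhindered CH2 terminus of the primary allylic bromide, which gives the linear prenyl group.

Step 3
Reactants: 5 [3,5-dimethoxy-4-(3-methylbut-2-enyl)phenoxy]tri(propan-2-yl)silane
Product: 6 3,5-dimethoxy-4-(3-methylbut-2-enyl)phenol
Conditions: TBAF, AcOH, THF, 0 °C → rt
Reagents that add atoms: none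
Why: Fluoride-induced cleavage of an aryl silyl ether; acetic acid buffers the electron-rich phenoxide, and the alkene and methyl ethers are inert.

Step 4
Reactants: 6 3,5-dimethoxy-4-(3-methylbut-2-enyl)phenol
Product: 7 3,5-dimethoxy-4-(3-methylbut-2-enyl)phenyl N-(propan-2-yl)carbamate
Conditions: iPrNCO, Et3N (cat.), CH2Cl2, rt
Reagents that add atoms: 2-isocyanatopropane (isopropyl isocyanate), CC(C)N=C=O
Why: Amine-catalysed addition of the phenol to an isocyanate (carbamoylation); the N-monoalkyl carbamate is a strong ortho director once N-silylated and is later cleaved under mild base.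

Step 5
Reactants: 7 3,5-dimethoxy-4-(3-methylbut-2-enyl)phenyl N-(propan-2-yl)carbamate
Product: 11 3,5-dimethoxy-4-(3-methylbut-2-enyl)-2-(trimethylsilyl)phenyl N-(propan-2-yl)carbamate, via N-silyl carbamate 8 (not isolated), via ortho-lithiated N-silyl carbamate 9 (not isolated), via N-silyl C-trimethylsilyl carbamate 10 (not isolated)
Conditions: TBSOTf, TMEDA, Et2O, 0 °C → rt; n-BuLi, TMEDA, −78 °C; TMSCl, −78 °C → rt; aq. NaHSO4
Reagents that add atoms: chlorotrimethylsilane (TMSCl), C[Si](C)(C)Cl
Why: Carbamate-directed ortho-lithiation after transient N-silylation by TBSOTf, then C-silylation; the two ortho positions are equivalent by symmetry and each lies between the carbamate and a methoxyl. At −78 °C ring lithiation by precoordination should outrun deprotonation of the benzylic–allylic CH2, and the hydrogen sulfate work-up removes the N-silyl group.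

Step 6
Reactants: 11 3,5-dimethoxy-4-(3-methylbut-2-enyl)-2-(trimethylsilyl)phenyl N-(propan-2-yl)carbamate
Product: 13 3,5-dimethoxy-4-(3-methylbut-2-enyl)-2-(trimethylsilyl)phenyl trifluoromethanesulfonate, via ortho-silylphenol 12 (not isolated)
Conditions: DBU, Et2NH, MeCN, 40 °C; then PhNTf2, rt
Reagents that add atoms: 1,1,1-trifluoro-N-phenyl-N-[(trifluoromethyl)sulfonyl]methanesulfonamide (PhNTf2), O=S(=O)(N(c1ccccc1)S(=O)(=O)C(F)(F)F)C(F)(F)F
Why: Base-induced elimination of the N-monoalkyl carbamate (the isocyanate is trapped by Et2NH) and triflation of the phenoxide in the same flask; the medium stays mildly basic, so the aryl–silicon bond and the alkene are not at risk.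

Step 7
Reactants: 14 (4-hydroxyphenyl)acetic acid
Product: 16 [4-(methoxymethoxy)phenyl]acetic acid, via methoxymethyl ester 15 (not isolated)
Conditions: MOMCl (2.5 equiv), iPr2NEt, CH2Cl2, 0 °C → rt; then LiOH, THF–H2O, rt; HCl to pH 3–4, 0 °C
Reagents that add atoms: chloro(methoxy)methane (MOMCl), COCCl
Why: O-Alkylation of phenol and carboxylate, then selective saponification of the labile methoxymethyl ester; the aryl acetal resists base and brief cold dilute acid.

Step 8
Reactants: 13 3,5-dimethoxy-4-(3-methylbut-2-enyl)-2-(trimethylsilyl)phenyl trifluoromethanesulfonate; 16 [4-(methoxymethoxy)phenyl]acetic acid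
Product: 19 1-[6-hydroxy-2,4-dimethoxy-3-(3-methylbut-2-enyl)phenyl]-2-[4-(methoxymethoxy)phenyl]ethan-1-one, via aryne 17 (not isolated), via aryl caesium ester adduct 18 (not isolated)
Conditions: 13 (1.3 equiv), CsF (4 equiv), THF, 125 °C (sealed tube); aq. NH4Cl
Reagents that add atoms: none
Why: Fluoride attacks the trimethylsilyl group of 13 and the ortho triflate leaves, releasing aryne 17, while further CsF converts 16 into its caesium carboxylate. The carboxylate oxygen adds to the aryne carbon remote from the flanking methoxyl (future C8a), giving aryl anion 18 with the charge on the carbon next to that methoxyl (future C4a). The carbanion attacks its own ester carbonyl through a four-membered transition structure and the C–O bond breaks, so the acyl group moves from oxygen to carbon (an anionic Fries-type 1,3 shift) and the caesium phenoxide of 19 results, protonated on work-up. The closest known reaction type is the insertion of arynes into the carbon–oxygen bond of carboxylic acids to give ortho-hydroxyaryl ketones, applied here to an arylacetic acid and a 3-alkoxy aryne. No ring is closed and no stereocentre is formed; the two skeletal bonds O1–C8a and C4–C4a are made. The regioselectivity is secured by the methoxyl beside the triple bond, whose inductive pull directs the nucleophile to the distal carbon and stabilises the carbanion next to oxygen, and the symmetric origin of 13 allows only this one aryne. The chemoselectivity needed, acyl shift instead of protonation of 18 to an aryl ester, is favoured by the high temperature and by holding the acid as its carboxylate; the chelated, hindered phenoxide of 19 is a poor partner for a second aryne. No Lewis or Brønsted acid is present, so the prenyl alkene and the acetal should survive, and an intramolecular ene reaction is impossible because the prenyl group is not on a carbon adjacent to the triple bond.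

Step 9
Reactants: 19 1-[6-hydroxy-2,4-dimethoxy-3-(3-methylbut-2-enyl)phenyl]-2-[4-(methoxymethoxy)phenyl]ethan-1-one
Product: 21 5,7-dimethoxy-3-[4-(methoxymethoxy)phenyl]-6-(3-methylbut-2-enyl)-4H-chromen-4-one, via enaminone 20 (not isolated)
Conditions: Me2NCH(OMe)2, toluene, 95 °C
Reagents that add atoms: 1,1-dimethoxy-N,N-dimethylmethanamine (DMF dimethyl acetal), COC(OC)N(C)C
Why: The amide acetal condenses at the methylene activated by carbonyl and aryl to give enaminone 20; the ortho phenol then adds to its β-carbon and dimethylamine is lost (addition–elimination). This is the standard deoxybenzoin-to-isoflavone closure and runs without acid.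

Step 10
Reactants: 21 5,7-dimethoxy-3-[4-(methoxymethoxy)phenyl]-6-(3-methylbut-2-enyl)-4H-chromen-4-one
Product: 22 3-(4-hydroxyphenyl)-5,7-dimethoxy-6-(3-methylbut-2-enyl)-4H-chromen-4-one
Conditions: HCl (3 M aq.), MeOH, 40 °C
Reagents that add atoms: none
Why: Acid-catalysed methanolysis of the aryl methoxymethyl acetal; it is run while O5 still carries its methyl group, so no free phenol flanks the prenyl alkene and chroman formation has no nucleophile.

Step 11
Reactants: 22 3-(4-hydroxyphenyl)-5,7-dimethoxy-6-(3-methylbut-2-enyl)-4H-chromen-4-one
Product: 23 gancaonin G, 5-hydroxy-3-(4-hydroxyphenyl)-7-methoxy-6-(3-methylbut-2-enyl)-4H-chromen-4-one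
Conditions: MgI2·OEt2 (3 equiv), THF, 60 °C; aq. NH4Cl, Na2S2O3
Reagents that add atoms: none
Why: Chelation-controlled ether cleavage: magnesium bridges the C4 carbonyl and O5 and iodide attacks the methyl group (SN2), while the 7-methoxyl cannot chelate and stays. The new 5-oxygen remains bound in the magnesium chelate until work-up and should not add to the prenyl alkene; magnesium iodide etherate is an established reagent for selective cleavage of methyl ethers ortho to a carbonyl group.

## Compound list

1 | 3,5-dimethoxyphenol | COc1cc(O)cc(OC)c1 | starting material
2 | (3,5-dimethoxyphenoxy)tri(propan-2-yl)silane | COc1cc(O[Si](C(C)C)(C(C)C)C(C)C)cc(OC)c1 | intermediate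
3 | 1-bromo-3-methylbut-2-ene (prenyl bromide) | CC(C)=CCBr | starting material
4 | [2,6-dimethoxy-4-(triisopropylsilyloxy)phenyl]lithium | [Li]c1c(OC)cc(O[Si](C(C)C)(C(C)C)C(C)C)cc1OC | intermediate
5 | [3,5-dimethoxy-4-(3-methylbut-2-enyl)phenoxy]tri(propan-2-yl)silane | COc1cc(O[Si](C(C)C)(C(C)C)C(C)C)cc(OC)c1CC=C(C)C | intermediate
6 | 3,5-dimethoxy-4-(3-methylbut-2-enyl)phenol | COc1cc(O)cc(OC)c1CC=C(C)C | intermediate
7 | 3,5-dimethoxy-4-(3-methylbut-2-enyl)phenyl N-(propan-2-yl)carbamate | COc1cc(OC(=O)NC(C)C)cc(OC)c1CC=C(C)C | intermediate
8 | 3,5-dimethoxy-4-(3-methylbut-2-enyl)phenyl N-[tert-butyl(dimethyl)silyl]-N-(propan-2-yl)carbamate | COc1cc(OC(=O)N(C(C)C)[Si](C)(C)C(C)(C)C)cc(OC)c1CC=C(C)C | intermediate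
9 | [2-({[tert-butyl(dimethyl)silyl](propan-2-yl)carbamoyl}oxy)-4,6-dimethoxy-5-(3-methylbut-2-enyl)phenyl]lithium | COc1cc(OC(=O)N(C(C)C)[Si](C)(C)C(C)(C)C)c([Li])c(OC)c1CC=C(C)C | intermediate
10 | 3,5-dimethoxy-4-(3-methylbut-2-enyl)-2-(trimethylsilyl)phenyl N-[tert-butyl(dimethyl)silyl]-N-(propan-2-yl)carbamate | COc1cc(OC(=O)N(C(C)C)[Si](C)(C)C(C)(C)C)c([Si](C)(C)C)c(OC)c1CC=C(C)C | intermediate
11 | 3,5-dimethoxy-4-(3-methylbut-2-enyl)-2-(trimethylsilyl)phenyl N-(propan-2-yl)carbamate | COc1cc(OC(=O)NC(C)C)c([Si](C)(C)C)c(OC)c1CC=C(C)C | intermediate
12 | 3,5-dimethoxy-4-(3-methylbut-2-enyl)-2-(trimethylsilyl)phenol (formed as its amidinium phenoxide) | COc1cc(O)c([Si](C)(C)C)c(OC)c1CC=C(C)C | intermediate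
13 | 3,5-dimethoxy-4-(3-methylbut-2-enyl)-2-(trimethylsilyl)phenyl trifluoromethanesulfonate | COc1cc(OS(=O)(=O)C(F)(F)F)c([Si](C)(C)C)c(OC)c1CC=C(C)C | intermediate
14 | (4-hydroxyphenyl)acetic acid | O=C(O)Cc1ccc(O)cc1 | starting material
15 | methoxymethyl [4-(methoxymethoxy)phenyl]acetate | COCOC(=O)Cc1ccc(OCOC)cc1 | intermediate
16 | [4-(methoxymethoxy)phenyl]acetic acid | COCOc1ccc(CC(=O)O)cc1 | intermediate
17 | 3,5-dimethoxy-4-(3-methylbut-2-enyl)benzyne (1,2-didehydrobenzene) | COC1=C(CC=C(C)C)C(OC)=CC#C1 | intermediate
18 | {2-[({4-(methoxymethoxy)phenyl}acetyl)oxy]-4,6-dimethoxy-5-(3-methylbut-2-enyl)phenyl}caesium | COCOc1ccc(CC(=O)Oc2cc(OC)c(CC=C(C)C)c(OC)c2[Cs])cc1 | intermediate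
19 | 1-[6-hydroxy-2,4-dimethoxy-3-(3-methylbut-2-enyl)phenyl]-2-[4-(methoxymethoxy)phenyl]ethan-1-one | COCOc1ccc(CC(=O)c2c(O)cc(OC)c(CC=C(C)C)c2OC)cc1 | intermediate
20 | (2E)-3-(dimethylamino)-1-[6-hydroxy-2,4-dimethoxy-3-(3-methylbut-2-enyl)phenyl]-2-[4-(methoxymethoxy)phenyl]prop-2-en-1-one | CN(C)/C=C(\c1ccc(OCOC)cc1)C(=O)c1c(O)cc(OC)c(CC=C(C)C)c1OC | intermediate
21 | 5,7-dimethoxy-3-[4-(methoxymethoxy)phenyl]-6-(3-methylbut-2-enyl)-4H-chromen-4-one | COCOc1ccc(-c2coc3cc(OC)c(CC=C(C)C)c(OC)c3c2=O)cc1 | intermediate
22 | 3-(4-hydroxyphenyl)-5,7-dimethoxy-6-(3-methylbut-2-enyl)-4H-chromen-4-one | COc1cc2occ(-c3ccc(O)cc3)c(=O)c2c(OC)c1CC=C(C)C | intermediate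
23 | gancaonin G, 5-hydroxy-3-(4-hydroxyphenyl)-7-methoxy-6-(3-methylbut-2-enyl)-4H-chromen-4-one | COc1cc2occ(-c3ccc(O)cc3)c(=O)c2c(O)c1CC=C(C)C | target

## Step count and risk

Total step count: 11. Longest linear sequence: 10 steps (steps 1–6 and 8–11); step 7 is the one-step side branch.

Least certain steps:

**Step 8 (key step).** The aryl anion 18 may be protonated before the acyl shift, which would stop at O-arylation, and the product phenoxide or its enolate may capture a second aryne.
- Fallback: it sets out from 7 and 16 and comes back at 19. It reaches the same carbanion position by deprotonation instead of by carboxylate addition.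
- 16 is converted with carbonyldiimidazole and MeNHOMe·HCl into N-methoxy-N-methyl-2-[4-(methoxymethoxy)phenyl]acetamide F1.
- 7 is N-silylated and lithiated as in step 5 to give 9, which is quenched at −78 °C with F1 instead of the chlorosilane.
- After the hydrogen sulfate work-up the ketone 2-{[4-(methoxymethoxy)phenyl]acetyl}-3,5-dimethoxy-4-(3-methylbut-2-enyl)phenyl N-(propan-2-yl)carbamate F2 is obtained.
- Et2NH and DBU in MeCN then remove the carbamate as in step 6 and give 19.
- The weak point of this directed-metalation acylation is enolisation of F1 by the hindered aryllithium.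

**Step 5.** Deprotonation at the benzylic–allylic CH2 of the prenyl group may compete with ring lithiation, and the carbamoyl group may shift to carbon on warming.
- Fallback: it sets out from 6 and comes back at 13. It replaces deprotonation by halogen–metal exchange.
- 6 is iodinated at one of its two equivalent ortho positions (I2, NaHCO3, THF–H2O, 0 °C) to 2-iodo-3,5-dimethoxy-4-(3-methylbut-2-enyl)phenol F3.
- F3 is O-silylated with hexamethyldisilazane to [2-iodo-3,5-dimethoxy-4-(3-methylbut-2-enyl)phenoxy]trimethylsilane F4.
- n-BuLi at −100 °C gives, by iodine–lithium exchange, [2,4-dimethoxy-3-(3-methylbut-2-enyl)-6-(trimethylsilyloxy)phenyl]lithium F5.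
- Its 1,3 oxygen-to-carbon silyl shift (retro-Brook rearrangement) furnishes the lithium salt of 12, which PhNTf2 converts into 13.

**Step 2.** Lithiation next to the silyloxy group with silyl migration, or allylic transposition in the alkylation, would give isomeric products.
- Fallback: it sets out from 3 and comes back at 6, replacing steps 1–3.
- Purchased 1,3-dimethoxybenzene F6 is lithiated at its only doubly activated position to (2,6-dimethoxyphenyl)lithium F7 and alkylated with 3 to 1,3-dimethoxy-2-(3-methylbut-2-enyl)benzene F8.
- Sterically controlled C–H borylation ([Ir(OMe)(cod)]2, 4,4'-di-tert-butyl-2,2'-bipyridine, B2pin2, THF, 60 °C) at the only ring C–H without an ortho neighbour gives 2-[3,5-dimethoxy-4-(3-methylbut-2-enyl)phenyl]-4,4,5,5-tetramethyl-1,3,2-dioxaborolane F9.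
- NaBO3·4H2O in THF–H2O oxidises the C–B bond and gives 6.
- Here the ring regiochemistry is secure; the open question is tolerance of the trisubstituted alkene in the borylation.

**Step 11.** Ether cleavage at the crowded peri position may be sluggish, and prolonged heating or work-up may let the liberated 5-hydroxyl add to the prenyl double bond.
- Fallback: it sets out from 21 and comes back at 23, merging steps 10 and 11; no new compound is made.
- 21 is treated with BCl3 in CH2Cl2 at −78 °C and quenched into cold aqueous NaHCO3.
- The boron chelate between the C4 carbonyl and O5 cleaves the peri methyl ether at low temperature, and the acetal on ring B falls in the same operation.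
- O5 stays bound to boron until the basic quench, so the free phenol and acid never meet in solution.

## Further compounds

F1 | step 8 | N-methoxy-N-methyl-2-[4-(methoxymethoxy)phenyl]acetamide | COCOc1ccc(CC(=O)N(C)OC)cc1
F2 | step 8 | 2-{[4-(methoxymethoxy)phenyl]acetyl}-3,5-dimethoxy-4-(3-methylbut-2-enyl)phenyl N-(propan-2-yl)carbamate | COCOc1ccc(CC(=O)c2c(OC(=O)NC(C)C)cc(OC)c(CC=C(C)C)c2OC)cc1
F3 | step 5 | 2-iodo-3,5-dimethoxy-4-(3-methylbut-2-enyl)phenol | COc1cc(O)c(I)c(OC)c1CC=C(C)C
F4 | step 5 | [2-iodo-3,5-dimethoxy-4-(3-methylbut-2-enyl)phenoxy]trimethylsilane | COc1cc(O[Si](C)(C)C)c(I)c(OC)c1CC=C(C)C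
F5 | step 5 | [2,4-dimethoxy-3-(3-methylbut-2-enyl)-6-(trimethylsilyloxy)phenyl]lithium | COc1cc(O[Si](C)(C)C)c([Li])c(OC)c1CC=C(C)C
F6 | step 2 | 1,3-dimethoxybenzene (purchased) | COc1cccc(OC)c1
F7 | step 2 | (2,6-dimethoxyphenyl)lithium | COc1cccc(OC)c1[Li]
F8 | step 2 | 1,3-dimethoxy-2-(3-methylbut-2-enyl)benzene | COc1cccc(OC)c1CC=C(C)C
F9 | step 2 | 2-[3,5-dimethoxy-4-(3-methylbut-2-enyl)phenyl]-4,4,5,5-tetramethyl-1,3,2-dioxaborolane | COc1cc(B2OC(C)(C)C(C)(C)O2)cc(OC)c1CC=C(C)C
F0 | step 11 | none | none
A1 | alternative 1 | 2-[4-(benzyloxy)phenyl]-1-[2-(ethenyloxy)-4,6-dimethoxyphenyl]prop-2-en-1-one | C=COc1cc(OC)cc(OC)c1C(=O)C(=C)c1ccc(OCc2ccccc2)cc1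
A2 | alternative 1 | Mo(N-2,6-iPr2C6H3)(CHCMe2Ph)[OCMe(CF3)2]2 | CC(C)c1cccc(C(C)C)c1N=[Mo](=CC(C)(C)c1ccccc1)(OC(C)(C(F)(F)F)C(F)(F)F)OC(C)(C(F)(F)F)C(F)(F)F
A3 | alternative 1 | 4'-benzyloxy-5,7-dimethoxyisoflavone | COc1cc(OC)c2c(c1)occ(-c1ccc(OCc3ccccc3)cc1)c2=O
A4 | alternative 2 | 2-(2-diazoacetyl)-5-[4-(tert-butyldimethylsilyloxy)phenyl]-4H-pyran-4-one | O=C(C=[N+]=[N-])c1cc(=O)c(-c2ccc(O[Si](C)(C)C(C)(C)C)cc2)co1
A5 | alternative 2 | 1-methoxy-5-methylhex-4-en-1-yne | COC#CCC=C(C)C
A6 | alternative 2 | 4'-O-tert-butyldimethylsilyl gancaonin G | COc1cc2occ(-c3ccc(O[Si](C)(C)C(C)(C)C)cc3)c(=O)c2c(O)c1CC=C(C)C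
A7 | alternative 3 | 1-iodo-2,4-dimethoxy-3-(3-methylbut-2-enyl)-6-{(E)-2-[4-(methoxymethoxy)phenyl]ethenoxy}benzene | COCOc1ccc(/C=C/Oc2cc(OC)c(CC=C(C)C)c(OC)c2I)cc1
A8 | alternative 3 | carbon monoxide | [C-]#[O+]
A9 | alternative 3 | Pd(OAc)2 (palladium diacetate) | CC(=O)[O-].CC(=O)[O-].[Pd+2]
A10 | alternative 3 | PCy3 (tricyclohexylphosphane) | C1CCC(CC1)P(C1CCCCC1)C1CCCCC1
A11 | alternative 3 | CsOPiv (caesium 2,2-dimethylpropanoate) | CC(C)(C)C(=O)[O-].[Cs+]
A12 | alternative 3 | 5,7-dimethoxy-4'-(methoxymethoxy)-6-(3-methylbut-2-enyl)isoflavone (identical with 21) | COCOc1ccc(-c2coc3cc(OC)c(CC=C(C)C)c(OC)c3c2=O)cc1
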